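## Retrosynthetic overview

1. Target 14 comes from Z-allylic diol 13 by chemoselective MnO2 oxidation. 13 comes from tertiary carbinol 12 by the key C–O bond formation: a hydroxyl-anchored oxo-vanadium [3,3] transposition that makes the allylic C–O bond and fixes the Z tetrasubstituted alkene.
2. 12 comes from keto alcohol 11 (isopropenyl addition). 11 comes from allyl ketone 9 by a second C–O bond formation (anti-Markovnikov hydroboration/oxidation).
3. 9 comes from enone 7 by one-pot Me2CuLi conjugate addition and enolate allylation; the C4 methyl of 7 controls both new stereocentres.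
4. 7 comes from anisole 4 by Birch reduction/hydrolysis to 6, then enantioselective amine-catalysed β,γ→α,β isomerisation (the only catalyst-controlled centre).
5. 4 comes from benzyl chloride 1 and farnesyl bromide 2. The only ring is the anisole ring carried through, so there is no ring-forming step.

Abbreviation: hFar = (3E,7E)-4,8,12-trimethyltrideca-3,7,11-trien-1-yl (homofarnesyl).

Assumption: 1 and 2 are taken as catalogue compounds, and which pseudoenantiomer of the step 3 amine catalyst gives the 4R enone is settled by one test run.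

## Route

**Step 1**
Reactants: 1 2-(chloromethyl)-4-methoxy-1-methylbenzene; 2 (2E,6E)-farnesyl bromide
Product: 4 4-methoxy-1-methyl-2-hFar-benzene, via benzylic Grignard reagent 3 (not isolated)
Conditions: Mg, THF, 0 °C (slow addition of 1); then 2, Li2CuCl4 (3 mol%), THF, −40 → 0 °C
Reagents that add atoms: none
Why: Copper-catalysed sp3–sp3 Grignard cross-coupling (Kochi type) of a benzylic Grignard reagent with a primary allylic bromide proceeds by direct alpha substitution in THF at low temperature, so the Ar–CH2–CH2–CH= link is formed with the E,E geometry of 2 intact; no stereocentre is formed.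

**Step 2**
Reactants: 4 4-methoxy-1-methyl-2-hFar-benzene
Product: 6 4-methyl-3-hFar-cyclohex-3-en-1-one, via dihydroanisole 5 (not isolated)
Conditions: Li, NH3(l), THF, t-BuOH, −78 → −33 °C; NH4Cl; crude 5, (CO2H)2 (cat.), THF/MeOH/H2O, rt
Reagents that add atoms: water, O
Why: Birch reduction leaves the ring double bonds at the methoxy carbon and between the two alkyl-bearing carbons (the isolated chain alkenes are inert to Li/NH3), and mild oxalic acid hydrolysis of the enol ether gives the non-conjugated ketone without moving the tetrasubstituted double bond; no stereocentre is formed.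

**Step 3**
Reactants: 6 4-methyl-3-hFar-cyclohex-3-en-1-one
Product: 7 (4R)-4-methyl-3-hFar-cyclohex-2-en-1-one
Conditions: 9-amino-9-deoxy-epi-cinchona primary amine catalyst (10 mol%), ArCO2H (20 mol%), PhMe, −20 °C → rt
Reagents that add atoms: none
Why: In this amine-catalysed enantioselective olefin isomerisation (biomimetic proton transfer) the primary amine condenses to a dienamine and the protonated quinuclidine of the catalyst delivers the proton to one face of the gamma carbon, which sets C4 as R before hydrolysis releases the conjugated enone.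

**Step 4**
Reactants: 7 (4R)-4-methyl-3-hFar-cyclohex-2-en-1-one
Product: 9 (2S,3R,4R)-3,4-dimethyl-2-(prop-2-en-1-yl)-3-hFar-cyclohexan-1-one, via lithium enolate 8 (not isolated)
Conditions: Me2CuLi (2 equiv, from MeLi and CuI), Et2O, −20 → 0 °C; then allyl bromide (6 equiv), HMPA, THF, −40 → 0 °C; NH4Cl
Reagents that add atoms: lithium dimethylcuprate, [Li+].C[Cu-]C; allyl bromide, C=CCBr
Why: In this cuprate conjugate addition followed by enolate C-alkylation, methyl adds axially anti to the pseudoaxial C4 methyl (quaternary centre 3R, new methyl trans to the C4 methyl), and enolate 8 is then allylated through the half-chair with the C4 methyl equatorial and the hFar chain pseudoaxial, on the face anti to that chain and free of any syn-axial methyl, which sets C2 as S (allyl trans to the chain, cis to the new methyl).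

**Step 5**
Reactants: 9 (2S,3R,4R)-3,4-dimethyl-2-(prop-2-en-1-yl)-3-hFar-cyclohexan-1-one
Product: 11 (2S,3R,4R)-2-(3-hydroxypropyl)-3,4-dimethyl-3-hFar-cyclohexan-1-one, via pinacol boronate 10 (not isolated)
Conditions: HBpin (1.3 equiv), [Ir(cod)Cl]2 (1.5 mol%), dppm (3 mol%), CH2Cl2, rt; then H2O2, pH 7 phosphate buffer, THF, 0 °C → rt
Reagents that add atoms: pinacolborane, B1OC(C)(C)C(C)(C)O1 (its boron is kept only in 10); hydrogen peroxide, OO (oxygen of the new hydroxyl)
Why: Iridium-catalysed anti-Markovnikov hydroboration with pinacolborane takes only the monosubstituted alkene (not the trisubstituted alkenes or the ketone), and buffered peroxide oxidation turns C–B into the primary C–O bond without base that could epimerise C2; no new stereocentre.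

**Step 6**
Reactants: 11 (2S,3R,4R)-2-(3-hydroxypropyl)-3,4-dimethyl-3-hFar-cyclohexan-1-one
Product: 12 (1R,2S,3R,4R)-2-(3-hydroxypropyl)-3,4-dimethyl-1-(prop-1-en-2-yl)-3-hFar-cyclohexan-1-ol
Conditions: CH2=C(Me)MgBr (4 equiv), CeCl3 (4 equiv), THF, −78 → 0 °C; NH4Cl
Reagents that add atoms: isopropenylmagnesium bromide, C=C(C)[Mg]Br
Why: Organocerium 1,2-addition (Imamoto conditions) suppresses enolisation of the hindered ketone, and equatorial attack on the chair whose axial C3 methyl blocks the axial path should give mainly the 1R carbinol (hydroxyl cis to the hydroxypropyl arm), a centre that is erased in step 7.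

**Step 7**
Reactants: 12 (1R,2S,3R,4R)-2-(3-hydroxypropyl)-3,4-dimethyl-1-(prop-1-en-2-yl)-3-hFar-cyclohexan-1-ol
Product: 13 (2Z)-2-[(2S,3R,4R)-2-(3-hydroxypropyl)-3,4-dimethyl-3-hFar-cyclohexylidene]propan-1-ol
Conditions: VO(OSiPh3)3 (10 mol%), 4 Å molecular sieves, PhMe (0.01 M), 40–60 °C; aq. NaHCO3
Reagents that add atoms: none
Why: Proposed new method: the primary hydroxyl of 12 anchors the oxo-vanadium centre and the hindered tertiary hydroxyl then closes a cyclic vanadium diester, so the [3,3] oxo shift (the V–O–C1 bond breaks while V=O forms the new C–O bond at the terminal CH2 of the isopropenyl group) must pass through a chair transition state in which ring carbon C2, tied to vanadium through the hydroxypropyl arm, is gauche to vanadium and hence pseudoaxial, and a pseudoaxial group ends up cis to the new CH2O group, giving the Z tetrasubstituted alkene, while the poor leaving-group ability of a vanadium ester (compared with a ReO4 ester) disfavours ionisation to an allyl cation that the pendant hydroxyl or the chain alkene would trap; the closest known reaction type is the undirected oxo-vanadium- or oxo-rhenium-catalysed 1,3-transposition of tertiary allylic alcohols (linalool to geraniol/nerol, nerolidol to farnesol), combined here with the alkoxide-anchoring principle of hydroxyl-directed vanadium epoxidation.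

**Step 8**
Reactants: 13 (2Z)-2-[(2S,3R,4R)-2-(3-hydroxypropyl)-3,4-dimethyl-3-hFar-cyclohexylidene]propan-1-ol
Product: 14 (2Z)-2-[(2S,3R,4R)-2-(3-hydroxypropyl)-3,4-dimethyl-3-hFar-cyclohexylidene]propanal
Conditions: MnO2 (activated, 20 equiv), CH2Cl2, rt
Reagents that add atoms: none
Why: MnO2 allylic oxidation takes only the allylic primary alcohol, leaves the saturated primary alcohol untouched and does not isomerise the tetrasubstituted alkene, so the Z enal of the target is obtained with all three ring stereocentres unchanged.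

## Compound list

1 | 2-(chloromethyl)-4-methoxy-1-methylbenzene | COc1ccc(C)c(CCl)c1 | starting material
2 | (2E,6E)-farnesyl bromide | CC(C)=CCC/C(C)=C/CC/C(C)=C/CBr | starting material
3 | (5-methoxy-2-methylbenzyl)magnesium chloride | COc1ccc(C)c(C[Mg]Cl)c1 | intermediate
4 | 4-methoxy-1-methyl-2-hFar-benzene | CC(C)=CCC/C(C)=C/CC/C(C)=C/CCc1cc(OC)ccc1C | intermediate
5 | 1-methoxy-4-methyl-5-hFar-cyclohexa-1,4-diene | CC(C)=CCC/C(C)=C/CC/C(C)=C/CCC1=C(C)CC=C(OC)C1 | intermediate
6 | 4-methyl-3-hFar-cyclohex-3-en-1-one | CC(C)=CCC/C(C)=C/CC/C(C)=C/CCC1=C(C)CCC(=O)C1 | intermediate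
7 | (4R)-4-methyl-3-hFar-cyclohex-2-en-1-one | CC(C)=CCC/C(C)=C/CC/C(C)=C/CCC1=CC(=O)CC[C@H]1C | intermediate
8 | lithium (3R,4R)-3,4-dimethyl-3-hFar-cyclohex-1-en-1-olate | [Li+].CC(C)=CCC/C(C)=C/CC/C(C)=C/CC[C@]1(C)[C@H](C)CCC([O-])=C1 | intermediate
9 | (2S,3R,4R)-3,4-dimethyl-2-(prop-2-en-1-yl)-3-hFar-cyclohexan-1-one | CC(C)=CCC/C(C)=C/CC/C(C)=C/CC[C@]1(C)[C@H](C)CCC(=O)[C@H]1CC=C | intermediate
10 | (2S,3R,4R)-3,4-dimethyl-2-[3-(4,4,5,5-tetramethyl-1,3,2-dioxaborolan-2-yl)propyl]-3-hFar-cyclohexan-1-one | CC(C)=CCC/C(C)=C/CC/C(C)=C/CC[C@]1(C)[C@H](C)CCC(=O)[C@H]1CCCB2OC(C)(C)C(C)(C)O2 | intermediate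
11 | (2S,3R,4R)-2-(3-hydroxypropyl)-3,4-dimethyl-3-hFar-cyclohexan-1-one | CC(C)=CCC/C(C)=C/CC/C(C)=C/CC[C@]1(C)[C@H](C)CCC(=O)[C@H]1CCCO | intermediate
12 | (1R,2S,3R,4R)-2-(3-hydroxypropyl)-3,4-dimethyl-1-(prop-1-en-2-yl)-3-hFar-cyclohexan-1-ol | CC(C)=CCC/C(C)=C/CC/C(C)=C/CC[C@]1(C)[C@H](C)CC[C@](O)(C(C)=C)[C@H]1CCCO | intermediate
13 | (2Z)-2-[(2S,3R,4R)-2-(3-hydroxypropyl)-3,4-dimethyl-3-hFar-cyclohexylidene]propan-1-ol | CC(C)=CCC/C(C)=C/CC/C(C)=C/CC[C@]1(C)[C@H](C)CC/C(=C(\C)CO)[C@H]1CCCO | intermediate
14 | (2Z)-2-[(2S,3R,4R)-2-(3-hydroxypropyl)-3,4-dimethyl-3-hFar-cyclohexylidene]propanal | CC(C)=CCC/C(C)=C/CC/C(C)=C/CC[C@]1(C)[C@H](C)CC/C(=C(\C)C=O)[C@H]1CCCO | target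

## Step count and risks

Total step count: 8. Longest linear sequence: 8 steps (1 or 2 to 14).

The three steps most likely to fail:

Step 7 (the proposed new transposition). It can fail in three ways: the ordinary non-chelated pathway may compete and give E/Z mixtures; ionisation may lead to a fused tetrahydropyran (attack of the hydroxypropyl oxygen) or to cation–olefin cyclisation; and the minor C1 epimer of 12 cannot chelate. The geometry of 13 is checked by NOE between the allylic CH2 and H-2. The fallback uses known chemistry and sets out from 12. The primary hydroxyl is silylated (TBSCl, imidazole, CH2Cl2) to give the tert-butyldimethylsilyl ether F1. Babler–Dauben oxidative transposition with pyridinium chlorochromate, [C5H5NH][CrO3Cl], in CH2Cl2 then gives the Z enal silyl ether F2 under substrate control only, together with the E enal silyl ether F3, which is removed by chromatography on AgNO3-doped silica. HF·pyridine in THF at 0 °C frees the alcohol and the fallback comes back to the route at 14, so that 13 and step 8 are not needed.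

Step 4 (cuprate addition and allylation). Addition to the β,β-disubstituted, γ-branched enone may be slow, and the hindered enolate 8 may equilibrate to the other alpha position or allylate on the wrong face. The ketone epimer wanted at C2 is estimated to be the less stable one, so it cannot be corrected by equilibration. The fallback sets out from 7. After the same Me2CuLi addition, enolate 8 is O-acylated with allyl chloroformate in THF to give the allyl enol carbonate F4. Decarboxylative Tsuji allylation with Pd(PPh3)4 in THF at rt then forms the C2–allyl bond regiospecifically under neutral conditions, the bulky allyl-palladium electrophile taking the same open face, and the fallback comes back to the route at 9.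

Step 3 (enantioselective isomerisation). The tetrasubstituted β,γ-alkene with a long chain may give incomplete enantiocontrol. The fallback sets out from 6. DBU in CH2Cl2 at rt gives the racemic enone F5, which is resolved by preparative chiral supercritical-fluid chromatography; the 4R enantiomer is collected and the fallback comes back to the route at 7.

## Further compounds

F1 | step 7 | (1R,2S,3R,4R)-2-[3-(tert-butyldimethylsilyloxy)propyl]-3,4-dimethyl-1-(prop-1-en-2-yl)-3-hFar-cyclohexan-1-ol | CC(C)=CCC/C(C)=C/CC/C(C)=C/CC[C@]1(C)[C@H](C)CC[C@](O)(C(C)=C)[C@H]1CCCO[Si](C)(C)C(C)(C)C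
F2 | step 7 | (2Z)-2-[(2S,3R,4R)-2-[3-(tert-butyldimethylsilyloxy)propyl]-3,4-dimethyl-3-hFar-cyclohexylidene]propanal | CC(C)=CCC/C(C)=C/CC/C(C)=C/CC[C@]1(C)[C@H](C)CC/C(=C(\C)C=O)[C@H]1CCCO[Si](C)(C)C(C)(C)C
F3 | step 7 | (2E)-2-[(2S,3R,4R)-2-[3-(tert-butyldimethylsilyloxy)propyl]-3,4-dimethyl-3-hFar-cyclohexylidene]propanal | CC(C)=CCC/C(C)=C/CC/C(C)=C/CC[C@]1(C)[C@H](C)CC/C(=C(/C)C=O)[C@H]1CCCO[Si](C)(C)C(C)(C)C
F4 | step 4 | allyl (3R,4R)-3,4-dimethyl-3-hFar-cyclohex-1-en-1-yl carbonate | CC(C)=CCC/C(C)=C/CC/C(C)=C/CC[C@]1(C)[C@H](C)CCC(OC(=O)OCC=C)=C1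
F5 | step 3 | racemic 4-methyl-3-hFar-cyclohex-2-en-1-one | CC(C)=CCC/C(C)=C/CC/C(C)=C/CCC1=CC(=O)CCC1C
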